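The readings come from a simulation for an exercise; noise was put on by code.

| setting | green | blue | flask |
|---|---|---|---|
| D | 5 mM | 5 mM | 5.0 mM |
| J | 1.1 equiv | 1.7 equiv | 1.10 equiv |
| L | 0.020 equiv | 0.020 equiv | 0.0200 equiv |
| remark | the very flask that is asked about, followed so far | run made earlier |  |
| time |  |  | 10 min |

| run | time / min | D / % | X / % |
|---|---|---|---|
| green | 0.417 | 94.7 | 0 |
| green | 0.833 | 89.6 | 0 |
| green | 1.33 | 82.4 | 0.8 |
| green | 2.50 | 73.2 | 0 |
| green | 5.00 | 55.4 | 0 |
| blue | 0.667 | 91.4 | 0.9 |
| blue | 2.00 | 78.2 | 0 |
| blue | 3.00 | 69.0 | 1.1 |
| blue | 5.00 | 57.0 | 0 |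
| blue | 8.00 | 44.7 | 0.2 |

(each reading ± 1 percentage point)

- part of the D that has reacted at 10 min
- share of the unused J that is free and not bound as E, at 10 min

- percent here means D units held: one Z counts as two
- what is said of G includes E
- steps thought possible: D + J + G -> X + 2 G; D + J -> X + G; L + G <-> Q; J + G <-> E; 2 D -> Z
- the earlier runs do not show how much of J is bound; that part of a forecast is a guess

The ratio of D lost to D left is what I follow here. X stays within scatter of zero in both runs, and at 5.00 min the blue run, with more J, holds 1.6 percentage points more D than green, so I take D to go by two D joining to Z. For that second-order step the ratio climbs in a straight line with time, and the last blue reading gives 0.155 /min, the lost-to-left slope; the last green reading gives 0.161 /min.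

Now I bracket the green flask at 10 min. From below stands what blue had lost by 8.00 min, 55.3%, good to 1 point, if, as I took above, the extra J in blue changes nothing in that loss. From above stands first-order decay carried on from that reading, 63.5%, which I expect to overshoot, because the first-order constant read within blue sinks from 0.135 /min at its first reading to 0.101 /min at its last. Inside, my slope gives a ratio of 1.55, so 60.7% reacted.

The forecast, reasoning that “J makes no difference”, says 60.3%, from 57.5% to 65%, a central figure inside my bracket and under my own, with 99.8% of the unused J free.

The green flask gives 60.1% reacted, inside the bracket, and >99.9% free.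

    D + J + G → X + 2 G (k = 3200 /M²/s)
    D + J → X + G (k = 0.00140 /M/s)
    L + G ⇌ Q, settled at all times (K = 5.90 × 10⁷ /M)
    J + G ⇌ E, settled at all times (K = 110 /M)
    2 D → Z (k = 0.250 /M/s)

A neighbouring flask takes 20 mM of D in place of 5.0 mM, with equivalents and time held. For two D joining to Z the slope carries the D charged as a factor, so 4.00 times the charge gives 0.619 /min, and at 10 min a ratio of 6.19, so 86.1% reacted. That neighbouring flask gives 85.9%, with D at 14.1%, Z at 85.3% and X at 0.600%.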